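The earlier runs and the new flask come from a simulation with made-up constants.

Watch one ratio.

| flask | starting material | partner | remark | time |
|---|---|---|---|---|
| red | 0.16 M | 1 equiv | run made earlier |  |
| violet | 0.16 M | 2 equiv | run made earlier |  |
| teal | 0.16 M | 3.4 equiv | run made earlier |  |
| larch | 0.16 M | 0.900 equiv |  | 30 h |
| cedar | 0.16 M | 1.80 equiv |  | 30 h |
| elm | 0.16 M | 3.60 equiv |  | 30 h |

| run | time / h | intermediate D / % | target / % | intermediate A / % | intermediate B / % | starting material / % |
|---|---|---|---|---|---|---|
| red | 2.50 | 0 | 21.8 | 5.3 | 1.4 | 69.9 |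
| red | 8.00 | 1.1 | 43.0 | 12.7 | 3.0 | 35.1 |
| red | 15.0 | 0.8 | 54.0 | 16.9 | 4.2 | 19.5 |
| red | 20.0 | 0.4 | 58.9 | 18.8 | 5.8 | 13.1 |
| red | 30.0 | 1.6 | 58.7 | 20.7 | 5.3 | 6.3 |
| violet | 6.00 | 0 | 60.9 | 7.4 | 5.1 | 25.1 |
| violet | 12.0 | 1.7 | 73.6 | 8.7 | 1.6 | 7.2 |
| violet | 20.0 | 1.7 | 80.3 | 8.7 | 3.0 | 1.1 |
| violet | 25.0 | 3.9 | 83.3 | 8.1 | 1.7 | 2.8 |
| violet | 30.0 | 3.7 | 82.6 | 10.4 | 2.4 | 0.7 |
| teal | 2.50 | 1.2 | 55.5 | 3.3 | 1.8 | 37.3 |
| teal | 8.00 | 0.6 | 84.6 | 4.7 | 2.4 | 6.9 |
| teal | 15.0 | 3.1 | 88.6 | 4.6 | 0.2 | 0 |
| teal | 20.0 | 2.0 | 90.0 | 2.9 | 1.2 | 0 |
| teal | 30.0 | 2.2 | 90.2 | 1.2 | 0 | 0 |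

(each reading ± 1 percentage point)

- a reading of intermediate B is of its free form alone

- which of these there is most of at the end, counted by the starting material in it, larch (target / intermediate B / starting material / intermediate A / intermediate D)
- which of these there is most of at the end, counted by the starting material in it, cedar (target / intermediate B / starting material / intermediate A / intermediate D)
- which of these there is most of at the end, counted by the starting material in it, elm (target / intermediate B / starting material / intermediate A / intermediate D)
- final amount of the leader among these, as a percentage of the starting material charged, in larch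
- final amount of the leader among these, as a percentage of the starting material charged, in cedar
- final amount of the leader among these, as a percentage of the starting material charged, in elm

Minutes. The kineticist proposed comparing two rates at one moment. Target forms as [starting material][partner] and intermediate A as [starting material], so [starting material] cancels from their ratio, which should then follow [partner]. Dividing target by intermediate A at the first reading, and that by charged [partner], gave 25.7 M⁻¹ in red and 30.9 M⁻¹ in teal. The analyst objected that teal's intermediate A reads 3.3% with a scatter of 1 percentage point, so these are rough readings. The meeting took their mean, 28.3 M⁻¹, as the selectivity factor per unit of [partner].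

The process chemist raised the drift: [partner] falls as target forms, so the ratio falls during a run. The meeting agreed to use mid-course [partner], the charge less half the charged [starting material], and to set the result against target over intermediate A plus intermediate D, supposing that D comes from A.

The analyst tested this on the runs. Red reads 2.63 against a reckoned 2.26, and violet reads 5.86 against 6.79. Teal reads 26.5 against 13.1, but its readings sum 6.4 points short, and that point was left open.

The chemist's own reckoning gives 1.81 for larch, down from 4.08 at the start, 5.89 for cedar and 14.0 for elm. Each stands above 1, so target should lead intermediate A in each flask.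

The forecast, reading along “a curve that rises steeply and then saturates”, named target as leader in each flask, at 54% in larch, 79% in cedar and 91% in elm. The flasks give target at 56.9% in larch, 79.1% in cedar and 90.2% in elm.

    2 starting material → self-condensation product (k = 1.60 × 10⁻⁴ M⁻¹ h⁻¹)
    intermediate B ⇌ intermediate C (K = 0.780, k = 0.100 h⁻¹)
    starting material + target → side product (k = 0.0270 M⁻¹ h⁻¹)
    partner + intermediate D ⇌ intermediate E (K = 3.50 M⁻¹, k = 0.200 M⁻¹ h⁻¹)
    starting material ⇌ intermediate B (K = 0.420, k = 0.0140 h⁻¹)
    partner + intermediate A ⇌ intermediate D (K = 18.0 M⁻¹, k = 0.0830 M⁻¹ h⁻¹)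
    starting material → intermediate A (k = 0.0260 h⁻¹)
    starting material + partner → target (k = 0.720 M⁻¹ h⁻¹)

With intermediate E counted beside intermediates A and D, target over that family stands at 2.38 in larch, 5.92 in cedar and 13.7 in elm. A neighbouring flask is elm with starting material at 0.064 M, the equivalents held, so its mid-course [partner] is 0.198 M and the ratio reckons to 5.62. It ends with target at 79.3%, intermediate A at 10.0%, intermediate D at 3.10% and intermediate E at 1.03%, a ratio of 5.61.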